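**Strategy.** The target is a methylene-bridged acylphloroglucinol–α-pyrone. Everything rests on cutting the bond between the bridging CH2 (kept on the benzene ring) and C-3 of the 4-hydroxy-2-pyrone ring. The key step copies the presumed biosynthesis: a Mannich base, whose CH2NMe2 sits ortho to the free C-4 hydroxyl (para to the acyl group) of the fully substituted benzene ring, loses dimethylamine on heating to an o-quinone methide. The pyrone captures it at C-3, its only unsubstituted ring carbon, flanked by the C-2 lactone carbonyl and the C-4 enol. One operation joins both halves and restores both aromatic rings. The arene comes from 5-methoxyresorcinol by two directed metalations; the pyrone from a β-keto ester dianion.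

Key step: step 8

Assumption: the target has no stereocentre and no stereogenic double bond (the prenyl alkene carries two identical methyl groups), so it is achiral and the route needs no stereocontrol.

**Route**

Step 1
Reactants: 1 methyl 3-oxopentanoate
Product: 3 methyl 4-methyl-3,5-dioxoheptanoate, via dilithium dienolate 2 (not isolated)
Conditions: LDA (2.2 equiv), THF, −78 → 0 °C; EtC(O)N(OMe)Me, −78 °C → rt; 1 M HCl
Reagents that add atoms: N-methoxy-N-methylpropanamide, CCC(=O)N(C)OC
Why: Huckin–Weiler γ-acylation, in which the dienolate should react at its more nucleophilic γ-carbon and the chelated tetrahedral adduct of the Weinreb amide survives until the acid quench, so over-addition and proton transfer to the product should not interfere.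

Step 2
Reactants: 3 methyl 4-methyl-3,5-dioxoheptanoate
Product: 4 6-ethyl-4-hydroxy-5-methyl-2H-pyran-2-one
Conditions: DBU (1.2 equiv), toluene, 80 °C; 1 M HCl
Reagents that add atoms: none
Why: Base-mediated enol lactonisation (the C-5 enolate oxygen attacks the ester carbonyl with loss of methoxide) followed by tautomerisation should give the aromatic 4-hydroxy-2-pyrone.

Step 3
Reactants: 5 5-methoxyresorcinol (5-methoxybenzene-1,3-diol)
Product: 6 1-methoxy-3,5-bis(methoxymethoxy)benzene
Conditions: NaH (2.4 equiv), DMF, 0 °C; MOMCl (2.4 equiv), 0 °C → rt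
Reagents that add atoms: chloromethyl methyl ether, COCCl
Why: Williamson-type O-alkylation of the bis-phenoxide should install two MOM acetals, which later serve as directing groups for metalation.

Step 4
Reactants: 6 1-methoxy-3,5-bis(methoxymethoxy)benzene
Product: 8 5-methoxy-1,3-bis(methoxymethoxy)-2-(3-methylbut-2-en-1-yl)benzene, via aryllithium 7 (not isolated)
Conditions: n-BuLi (1.1 equiv), THF, 0 °C → rt; CuI (10 mol %), prenyl bromide, −78 °C → rt
Reagents that add atoms: 1-bromo-3-methylbut-2-ene (prenyl bromide), CC(C)=CCBr
Why: Directed ortho-metalation should occur at the ring carbon flanked by both OMOM groups (two cooperating, chelating directors, stronger than OMe), and copper-catalysed SN2 allylation of the aryllithium then places the prenyl group between the two oxygens.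

Step 5
Reactants: 8 5-methoxy-1,3-bis(methoxymethoxy)-2-(3-methylbut-2-en-1-yl)benzene
Product: 10 1-[6-methoxy-2,4-bis(methoxymethoxy)-3-(3-methylbut-2-en-1-yl)phenyl]-2-methylpropan-1-one, via aryllithium 9 (not isolated)
Conditions: n-BuLi (1.2 equiv), TMEDA, THF, −20 → 0 °C; i-PrC(O)N(OMe)Me, −78 °C → rt; H2O
Reagents that add atoms: N-methoxy-N-methyl-2-methylpropanamide, CC(C)C(=O)N(C)OC
Why: A second directed ortho-metalation can only take place at one of the two remaining ring positions, which are equivalent by the mirror plane through C–OMe and C–prenyl and are each flanked by OMe and OMOM, and the Weinreb ketone synthesis should then stop at the aryl ketone.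

Step 6
Reactants: 10 1-[6-methoxy-2,4-bis(methoxymethoxy)-3-(3-methylbut-2-en-1-yl)phenyl]-2-methylpropan-1-one
Product: 11 1-[2,4-dihydroxy-6-methoxy-3-(3-methylbut-2-en-1-yl)phenyl]-2-methylpropan-1-one
Conditions: 3 M aq. HCl, MeOH, rt → 40 °C
Reagents that add atoms: none
Why: Acid-catalysed solvolysis of the two MOM acetals in methanol should be fast enough under mild conditions to spare the prenyl group, while the ketone and the aryl methyl ether are inert.

Step 7
Reactants: 11 1-[2,4-dihydroxy-6-methoxy-3-(3-methylbut-2-en-1-yl)phenyl]-2-methylpropan-1-one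
Product: 12 1-[3-[(dimethylamino)methyl]-4,6-dihydroxy-2-methoxy-5-(3-methylbut-2-en-1-yl)phenyl]-2-methylpropan-1-one
Conditions: CH2(NMe2)2 (1.5 equiv), 1,4-dioxane, rt → 50 °C
Reagents that add atoms: bis(dimethylamino)methane, CN(C)CN(C)C
Why: Phenolic Mannich reaction, in which the acidic phenol protonates the aminal to release the methyleneiminium ion, which can substitute only at the single unsubstituted ring carbon (ortho to the C-4 hydroxyl), and the acid-free medium leaves the prenyl group untouched.

Step 8
Reactants: 12 1-[3-[(dimethylamino)methyl]-4,6-dihydroxy-2-methoxy-5-(3-methylbut-2-en-1-yl)phenyl]-2-methylpropan-1-one and 4 6-ethyl-4-hydroxy-5-methyl-2H-pyran-2-one (1.5 equiv)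
Product: 14 6-ethyl-4-hydroxy-3-{[2,4-dihydroxy-6-methoxy-5-(2-methylpropanoyl)-3-(3-methylbut-2-en-1-yl)phenyl]methyl}-5-methyl-2H-pyran-2-one, via o-quinone methide 13 (not isolated)
Conditions: 1,4-dioxane, 90 °C, N2 stream
Reagents that add atoms: none
Why: Proton transfer from the acidic pyrone 4 to the benzylic amine and E1cB-type loss of dimethylamine through the ortho C-4 phenoxide generate o-quinone methide 13, whose exocyclic methylene is attacked by C-3 of the pyronate in a conjugate (Michael) addition; tautomerisation then restores the phenol and the 4-hydroxy-2-pyrone. The closest known reaction type is the thermal coupling of phenolic Mannich bases with cyclic 1,3-dicarbonyl C-nucleophiles such as 4-hydroxycoumarins and 4-hydroxy-2-pyrones via o-quinone methides, which is also the presumed biosynthetic union of such methylene-bridged dimers. No ring is closed and no stereocentre is formed. The step needs C- over O-alkylation of the ambident pyronate and mono- over bis-benzylation: O-adducts should revert to 13 whereas C-3 alkylation is irreversible and re-aromatises both rings, and the excess of 4 suppresses a second alkylation. Site selectivity is secured by the substrate, because C-3 is the only unsubstituted carbon of the pyrone (C-5 carries methyl) and every ring carbon of the arene is substituted, so 13 cannot be intercepted by a second phloroglucinol nucleus.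

**Compound list**

1 | methyl 3-oxopentanoate | CCC(=O)CC(=O)OC | starting material
2 | dilithium 1-methoxyhexa-1,3-diene-1,3-diolate (α,γ-dianion of 1; enolate geometry not defined) | CC=C(O[Li])C=C(OC)O[Li] | intermediate
3 | methyl 4-methyl-3,5-dioxoheptanoate (racemic at C-4, lost on lactonisation) | CCC(=O)C(C)C(=O)CC(=O)OC | intermediate
4 | 6-ethyl-4-hydroxy-5-methyl-2H-pyran-2-one | CCc1oc(=O)cc(O)c1C | intermediate
5 | 5-methoxyresorcinol (5-methoxybenzene-1,3-diol) | COc1cc(O)cc(O)c1 | starting material
6 | 1-methoxy-3,5-bis(methoxymethoxy)benzene | COCOc1cc(OC)cc(OCOC)c1 | intermediate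
7 | [4-methoxy-2,6-bis(methoxymethoxy)phenyl]lithium | [Li]c1c(OCOC)cc(OC)cc1OCOC | intermediate
8 | 5-methoxy-1,3-bis(methoxymethoxy)-2-(3-methylbut-2-en-1-yl)benzene | COCOc1cc(OC)cc(OCOC)c1CC=C(C)C | intermediate
9 | [2-methoxy-4,6-bis(methoxymethoxy)-5-(3-methylbut-2-en-1-yl)phenyl]lithium | [Li]c1c(OC)cc(OCOC)c(CC=C(C)C)c1OCOC | intermediate
10 | 1-[6-methoxy-2,4-bis(methoxymethoxy)-3-(3-methylbut-2-en-1-yl)phenyl]-2-methylpropan-1-one | CC(C)C(=O)c1c(OC)cc(OCOC)c(CC=C(C)C)c1OCOC | intermediate
11 | 1-[2,4-dihydroxy-6-methoxy-3-(3-methylbut-2-en-1-yl)phenyl]-2-methylpropan-1-one | CC(C)C(=O)c1c(OC)cc(O)c(CC=C(C)C)c1O | intermediate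
12 | 1-[3-[(dimethylamino)methyl]-4,6-dihydroxy-2-methoxy-5-(3-methylbut-2-en-1-yl)phenyl]-2-methylpropan-1-one | CC(C)C(=O)c1c(OC)c(CN(C)C)c(O)c(CC=C(C)C)c1O | intermediate
13 | 3-hydroxy-5-methoxy-6-methylidene-4-(2-methylpropanoyl)-2-(3-methylbut-2-en-1-yl)cyclohexa-2,4-dien-1-one (o-quinone methide) | CC(C)C(=O)C1=C(OC)C(=C)C(=O)C(CC=C(C)C)=C1O | intermediate
14 | 6-ethyl-4-hydroxy-3-{[2,4-dihydroxy-6-methoxy-5-(2-methylpropanoyl)-3-(3-methylbut-2-en-1-yl)phenyl]methyl}-5-methyl-2H-pyran-2-one | CCc1oc(=O)c(Cc2c(O)c(CC=C(C)C)c(O)c(C(=O)C(C)C)c2OC)c(O)c1C | target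

**Step count**

Total: 8 steps. Longest linear sequence: 6 steps (steps 3–8, from 5-methoxyresorcinol); the pyrone branch (steps 1–2) joins in step 8.

**Steps most likely to fail**

1. Step 8. The transient quinone methide may be consumed by self-condensation or oligomerisation, by O-alkylation that does not funnel back, or by a second benzylation of the pyrone, before clean C-3 capture. The fallback sets out from 11 and comes back at 14. Vilsmeier–Haack formylation of 11 (POCl3, DMF, MeCN, 0 °C → rt; aq. NaOAc) at its only free ring carbon should give 2,4-dihydroxy-6-methoxy-5-(2-methylpropanoyl)-3-(3-methylbut-2-en-1-yl)benzaldehyde F1. An organocatalytic three-component reductive alkylation of pyrone 4 with F1 and Hantzsch ester (L-proline cat., CH2Cl2, rt) would then pass through the Knoevenagel adduct, 3-arylidene pyran-2,4-dione F2, which is reduced in the flask by conjugate hydride transfer to 14. The same carbon–carbon connection is made by condensation and transfer hydrogenation, without thermal generation of a quinone methide.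

2. Step 5. Proton transfer from the α-C–H of the branched amide to the di-ortho-substituted aryllithium may outpace addition, which would simply return 8. The fallback sets out from 8 (through aryllithium 9) and comes back at 10. The aryllithium is trapped with the faster-adding, unhindered isobutyraldehyde (−78 °C → 0 °C; H2O) to give the racemic benzylic alcohol 1-[6-methoxy-2,4-bis(methoxymethoxy)-3-(3-methylbut-2-en-1-yl)phenyl]-2-methylpropan-1-ol F3, which is oxidised with Dess–Martin periodinane (CH2Cl2, NaHCO3, rt) to ketone 10. Acyl transfer is replaced by addition followed by oxidation.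

3. Step 6. During acidic MOM cleavage the prenyl group may cyclise onto a flanking free hydroxyl (chroman formation) or add HCl or methanol across its double bond. The fallback sets out from 5 and comes back at 11, with a fluoride-labile protecting group in place of MOM.
   - Protection of 5 (NaH, SEMCl, DMF) gives 1-methoxy-3,5-bis{[2-(trimethylsilyl)ethoxy]methoxy}benzene F4.
   - Lithiation as in step 4 gives aryllithium F5, and prenylation gives the prenylated bis-SEM ether F6.
   - Lithiation as in step 5 gives aryllithium F7, and acylation with the Weinreb amide gives the bis-SEM ketone F8.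
   - Cleavage with TBAF (DMPU or THF, 60 °C) releases 11 under non-acidic conditions, in which no carbocation can form next to the prenyl group.

**Further compounds**

F1 | step 8 | 2,4-dihydroxy-6-methoxy-5-(2-methylpropanoyl)-3-(3-methylbut-2-en-1-yl)benzaldehyde | CC(C)C(=O)c1c(OC)c(C=O)c(O)c(CC=C(C)C)c1O
F2 | step 8 | 6-ethyl-5-methyl-3-{[2,4-dihydroxy-6-methoxy-5-(2-methylpropanoyl)-3-(3-methylbut-2-en-1-yl)phenyl]methylidene}-2H-pyran-2,4(3H)-dione (not isolated; alkene geometry not defined, lost on reduction) | CCC1=C(C)C(=O)C(=Cc2c(O)c(CC=C(C)C)c(O)c(C(=O)C(C)C)c2OC)C(=O)O1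
F3 | step 5 | 1-[6-methoxy-2,4-bis(methoxymethoxy)-3-(3-methylbut-2-en-1-yl)phenyl]-2-methylpropan-1-ol (racemic) | CC(C)C(O)c1c(OC)cc(OCOC)c(CC=C(C)C)c1OCOC
F4 | step 6 | 1-methoxy-3,5-bis{[2-(trimethylsilyl)ethoxy]methoxy}benzene | COc1cc(OCOCC[Si](C)(C)C)cc(OCOCC[Si](C)(C)C)c1
F5 | step 6 | [4-methoxy-2,6-bis{[2-(trimethylsilyl)ethoxy]methoxy}phenyl]lithium (not isolated) | [Li]c1c(OCOCC[Si](C)(C)C)cc(OC)cc1OCOCC[Si](C)(C)C
F6 | step 6 | 5-methoxy-2-(3-methylbut-2-en-1-yl)-1,3-bis{[2-(trimethylsilyl)ethoxy]methoxy}benzene | COc1cc(OCOCC[Si](C)(C)C)c(CC=C(C)C)c(OCOCC[Si](C)(C)C)c1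
F7 | step 6 | [2-methoxy-5-(3-methylbut-2-en-1-yl)-4,6-bis{[2-(trimethylsilyl)ethoxy]methoxy}phenyl]lithium (not isolated) | [Li]c1c(OC)cc(OCOCC[Si](C)(C)C)c(CC=C(C)C)c1OCOCC[Si](C)(C)C
F8 | step 6 | 1-[6-methoxy-3-(3-methylbut-2-en-1-yl)-2,4-bis{[2-(trimethylsilyl)ethoxy]methoxy}phenyl]-2-methylpropan-1-one | CC(C)C(=O)c1c(OC)cc(OCOCC[Si](C)(C)C)c(CC=C(C)C)c1OCOCC[Si](C)(C)C
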